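# The target by mixed Kolbe coupling across C4–C5: synthesis design

## The problem

The target (23) is a straight C22 chain whose C3 and C6 are tied through an O–O bridge, so the only ring is a 1,2-dioxane (O1, O2, C3–C6). C1 is a methyl ester, C6 is a methoxy peroxyketal, and the tail from C7 carries a C10≡C11 alkyne conjugated to an E C12=C13 alkene and ends in a C21=C22 vinyl group.

There are two stereocentres, C3 (S) and C6 (R). C6 is a ketal carbon that epimerises in acidic methanol, and 23 is the epimer with the methoxy group axial (anomeric) and both carbon substituents equatorial. C3 can therefore set C6 by equilibration, but nothing in the molecule can set C3: it must be brought in enantiopure and turned into a C–OO bond stereospecifically.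

The peroxide will not survive hydride reagents, hydrogenation, dissolving metals or long contact with phosphines and low-valent metals. The peroxyketal is labile to aqueous acid, and base at C2 opens the ring by β-elimination and would erase C3. The same β-relationship forbids a leaving group on C3 while C1 is a carbonyl group. The enyne and the terminal alkene exclude hydrogenation and hydroboration and are best added late by an sp–sp2 coupling.

The feature that simplifies assembly is that C3 is a carbinol carbon between two methylenes (C2 and C4), the pattern of a 3-oxyglutaric acid. The C4–C5 bond joins two methylenes that each lie β to an oxygen-bearing carbon (C3 and C6), so cutting there leaves two β-oxygenated acetic acids.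

## Retrosynthesis

**C11–C12 (alkyne–alkene bond).** 23 is cut into the terminal alkyne 19, which is the complete dioxane core with a pent-4-ynyl stub, and (E)-1-iodoundeca-1,10-diene 22. A cut at C9–C10 would need an acetylide alkylation, that is, a strong base beside a peroxide and an ester. A cut at C12=C13 would create the alkene geometry at the last step. This cut removes eleven carbons and nearly all unsaturation from the sensitive half. The forward coupling must run at room temperature with a weak amine base so that the O–O bond and C3 are untouched.

**C6 configuration and C1 oxidation level.** 19 is the thermodynamic C6 epimer. It is traced to the C6-epimeric acid 18 through one acidic methanol step that esterifies C1 and equilibrates the ketal. 18 comes from the primary alcohol 17 by oxidation. Keeping C1 as an alcohol until the ring is closed is forced by the next cut.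

**O2–C3 (secondary C–O bond of the peroxide).** 17 is traced through its silyl ether 16 to the open-chain hydroperoxy ketal 15, in which the distal peroxide oxygen displaces a C3 mesylate (6-exo-tet, inversion).
- Conjugate addition of the hydroperoxide to a C2=C3 enoate is the shortest closure, but it would destroy the C3 centre and give racemic material.
- Opening a C1–C3 β-lactone with peroxide would keep C1 at the acid level, but it lacks precedent and invites attack at the acyl carbon.
- A sulfonate at C3 of an ester eliminates.

15 comes from ketone 14 by peroxyketalisation, and 14 from the dioxolane 13. The order is imposed by two side reactions: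
- C6 is unmasked only after O3 is sulfonylated, because a free 3-hydroxyl would close onto C6 under acid to a tetrahydrofuranyl ketal.
- Base is applied only after C6 is a peroxyketal, because a γ-mesyloxy ketone would close to a cyclopropyl ketone.

**Adjustments at C1 and O3.** 13 is traced to the diol 11 (primary silylation, secondary mesylation), 11 to the β-hydroxy ester 10, and 10 to the silyl ether 9. No C–C bond changes and the C3–O bond is never broken, so the configuration of 9 arrives intact at the mesylate.

**C4–C5 (key cut).** 9 is cut in the middle of its C3–C6 tether into the half-ester 2 and the ketal acid 8, each losing CO2 on coupling.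
- A C5–C6 cut would need acyl-anion chemistry on a long aliphatic aldehyde.
- A C3–C4 cut would be an acetate aldol that needs an auxiliary to set C3.

The C4–C5 cut gives a C5 piece that already holds the stereocentre and a C8 piece without one, both reached in a few steps. The forward reaction must favour cross- over homo-coupling, stop at the radical stage, couple faster than the C5 radical can cyclise onto the alkyne, and leave C3, the silyl ether, the dioxolane and the alkyne alone.

**Sources of the two acids.** 2 comes from the achiral anhydride 1 by enantioselective methanolysis. C3 is set by which of two enantiotopic carbonyl groups is opened. 8 comes from ester 7 by saponification, 7 from β-keto ester 6 by ketalisation, and 6 from hex-5-ynoic acid 3 and Meldrum's acid 4 by acylation and methanolysis.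

**Vinyl iodide.** 22 is cut at C12=C13 into dec-9-enal 21 and a one-carbon iodomethylene unit (Takai olefination). 21 comes from dec-9-en-1-ol 20.

## Roads not taken

**Alternative 1:** Both C–O bonds of the peroxide are cut, leaving hydrogen peroxide and the ketal β-lactone A2, which carries the whole chain.
- Forward step: hydrogen peroxide exchanges into the C6 dimethyl ketal; mild base then lets the peroxide anion open the lactone at C3 with inversion, giving acid A1 as C6 epimers. Acidic methanol would finish 23.
- Merits: the shortest end game. C1 stays at the acid level, a β-lactone cannot undergo E1cB elimination, and inversion is built in.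
- Weak points: opening a β-alkyl β-lactone at the alkyl carbon by a peroxide anion has not been shown. Hydroperoxide anions are strongly acyl-philic, so free peroxide with base is likely to perhydrolyse the lactone. A2 itself still needs an enantioselective synthesis, and the step is run on the fully elaborated, most valuable intermediate.
- Comparison: on step count this road is better. The chosen plan spends a reduction, a protection, a deprotection and a re-oxidation at C1 to make a sulfonate displacement possible. In return its ring closure is a reaction type already shown for 1,2-dioxanes, and C3 comes from a one-step desymmetrisation.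

**Alternative 2:** The cut is at C5–C6.
- Forward step: a thiazolium-derived carbene turns aldehyde A4 into an acyl-anion equivalent, which adds to the vinyl ketone A6 released in the flask from chloro keto ester A5, giving diketone A3.
- Merits: the whole carbon skeleton is joined in one catalytic, non-statistical C–C bond formation without protecting groups, and the C6 carbonyl arrives free. In these respects it is better than a Kolbe coupling that needs an excess of one partner.
- Weak points: A3 has no stereocentre. C3 would have to be made by an enantioselective ketone reduction in the presence of an enyne and two alkenes, and then inverted to the peroxide by the same kind of sequence used here. A6 polymerises easily, aliphatic aldehydes self-condense under carbene catalysis, and a 3,6-diketo ester tends to cyclise to furans or by aldol reaction.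
- Comparison: the chosen plan carries C3 from its first step and couples two partners that are inert to each other. It pays with a statistical coupling.

**Alternative 3:** The cuts are O2–C3, C1–C2 and the ester C–O bond.
- Forward step: divalent palladium (PdCl2 with CuCl2 as reoxidant) activates the terminal alkene of hydroperoxy ketal A8. The hydroperoxide adds at C3, and the alkylpalladium inserts CO and is methanolysed to A7, which after desilylation would be 19.
- Merits: by far the most step-economic road. The ring, C1 and the ester are made in one operation from CO and methanol.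
- Weak points: oxypalladation–carbonylation with a hydroperoxide nucleophile is not known. Palladium and copper salts decompose hydroperoxides, and CO is oxidised by them. The only stereocentre of A8 is the configurationally labile C6, so the product would be racemic unless a chiral ligand, for which there is no model, controlled the addition.
- Comparison: the chosen plan is much longer. It offers an absolute configuration that comes from a reliable desymmetrisation and a stereospecific substitution, and every step uses a known reaction type.

Key step: step 5

Assumption: the quinine-derived catalyst (DHQ)2AQN is taken to open 1 to the (3R) half-ester 2. If the sense of induction is the opposite, its quinidine-derived pseudo-enantiomer (DHQD)2AQN is used in the same way.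

Remark: compounds 15–18 are mixtures of C6 epimers (written 6RS); C6 is set in step 14.

## Route

Step 1
Reactants: 1 3-[(tert-butyldimethylsilyl)oxy]pentanedioic anhydride
Product: 2 (3R)-3-[(tert-butyldimethylsilyl)oxy]-5-methoxy-5-oxopentanoic acid
Conditions: (DHQ)2AQN (0.3 equiv), MeOH (10 equiv), Et2O, −40 °C
Reagents that add atoms: methanol, CO
Why: Alkaloid-catalysed alcoholytic desymmetrisation of a prochiral cyclic anhydride; the catalyst acts as a chiral general base and C3 is set by which enantiotopic carbonyl group is methanolysed.

Step 2
Reactants: 3 hex-5-ynoic acid; 4 2,2-dimethyl-1,3-dioxane-4,6-dione (Meldrum's acid)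
Product: 6 methyl 3-oxooct-7-ynoate, via acyl Meldrum's acid 5 (not isolated)
Conditions: N,N'-dicyclohexylcarbodiimide, DMAP, CH2Cl2, 0 °C → rt; filter, acid wash, concentrate; then MeOH, reflux
Reagents that add atoms: methanol, CO
Why: Carbodiimide-mediated C-acylation of Meldrum's acid followed by thermal methanolysis (loss of acetone and CO2 through an acyl ketene) is the standard route from an acid to its β-keto ester.

Step 3
Reactants: 6 methyl 3-oxooct-7-ynoate
Product: 7 methyl 2-[2-(pent-4-yn-1-yl)-1,3-dioxolan-2-yl]acetate
Conditions: ethylene glycol (5 equiv), TsOH·H2O (cat.), toluene, reflux, Dean–Stark trap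
Reagents that add atoms: ethylene glycol, OCCO
Why: Acid-catalysed ketalisation with azeotropic removal of water; the ketone reacts and the ester and alkyne do not.

Step 4
Reactants: 7 methyl 2-[2-(pent-4-yn-1-yl)-1,3-dioxolan-2-yl]acetate
Product: 8 2-[2-(pent-4-yn-1-yl)-1,3-dioxolan-2-yl]acetic acid
Conditions: LiOH·H2O (1.5 equiv), THF/H2O (3:1), 0 °C → rt; then 0.5 M HCl to pH 4 at 0 °C
Reagents that add atoms: lithium hydroxide, [Li+].[OH-]
Why: Ester saponification; the dioxolane is stable to base, and cold acidification only to pH 4 avoids unmasking the β-keto acid, which would decarboxylate.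

Step 5
Reactants: 2 (3R)-3-[(tert-butyldimethylsilyl)oxy]-5-methoxy-5-oxopentanoic acid (4 equiv); 8 2-[2-(pent-4-yn-1-yl)-1,3-dioxolan-2-yl]acetic acid (1 equiv)
Product: 9 methyl (3R)-3-[(tert-butyldimethylsilyl)oxy]-5-[2-(pent-4-yn-1-yl)-1,3-dioxolan-2-yl]pentanoate
Conditions: KOH (5 mol % of total acid), MeOH, undivided cell, smooth platinum anode and cathode, constant current 0.25 A cm−2, 10–20 °C, until the electrolyte turns slightly alkaline
Reagents that add atoms: none
Why: Mixed Kolbe electrolysis: each carboxylate is oxidised at the platinum anode to an acyloxy radical that loses CO2, and the two primary radicals (C4 from 2, C5 from 8) combine in the dense radical layer at the electrode to form the C4–C5 bond; the closest known reaction type is the cross-Kolbe coupling of O-protected β-hydroxy acids, which keeps the carbinol configuration. No ring closes and no stereocentre is formed; C3 lies one carbon from the radical and is carried through unchanged. Cross- against homo-coupling is statistical, so the one-step half-ester 2 is used in fourfold excess and its symmetrical dimer is removed by chromatography. Both radicals are primary and carry an electron-withdrawing β-oxygen, which disfavours further oxidation to cations and capture by methanol (Hofer–Moest pathway). By connectivity the C5 radical is a hex-5-ynyl radical (C5 to C10≡C11); its 5-exo-dig closure is a slow radical clock, and high current density on smooth platinum is chosen so that bimolecular coupling outruns it. Partial neutralisation keeps the methanol near neutral, so silyl ether, dioxolane, methyl ester and terminal alkyne should pass unchanged.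

Step 6
Reactants: 9 methyl (3R)-3-[(tert-butyldimethylsilyl)oxy]-5-[2-(pent-4-yn-1-yl)-1,3-dioxolan-2-yl]pentanoate
Product: 10 methyl (3R)-3-hydroxy-5-[2-(pent-4-yn-1-yl)-1,3-dioxolan-2-yl]pentanoate
Conditions: Bu4NF (1.5 equiv), AcOH (1.5 equiv), THF, 0 °C → rt
Reagents that add atoms: none
Why: Fluoride desilylation, buffered with acetic acid so that the β-alkoxide does not trigger elimination or ester exchange; the C3–O bond is not touched.

Step 7
Reactants: 10 methyl (3R)-3-hydroxy-5-[2-(pent-4-yn-1-yl)-1,3-dioxolan-2-yl]pentanoate
Product: 11 (3R)-5-[2-(pent-4-yn-1-yl)-1,3-dioxolan-2-yl]pentane-1,3-diol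
Conditions: LiBH4 (2 equiv), THF, 0 °C → rt
Reagents that add atoms: none
Why: Borohydride reduction of a β-hydroxy ester to the 1,3-diol; ketal and alkyne are inert, and C1 leaves the carbonyl level so that C3 can later carry a leaving group.

Step 8
Reactants: 11 (3R)-5-[2-(pent-4-yn-1-yl)-1,3-dioxolan-2-yl]pentane-1,3-diol
Product: 13 (3R)-1-[(tert-butyldiphenylsilyl)oxy]-5-[2-(pent-4-yn-1-yl)-1,3-dioxolan-2-yl]pentan-3-yl methanesulfonate, via primary silyl ether 12 (not isolated)
Conditions: TBDPSCl (1.05 equiv), Et3N (4 equiv), DMAP (cat.), CH2Cl2, 0 °C → rt; then MsCl (1.3 equiv), 0 °C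
Reagents that add atoms: tert-butyl(chloro)diphenylsilane, CC(C)(C)[Si](Cl)(c1ccccc1)c1ccccc1; methanesulfonyl chloride, CS(=O)(=O)Cl
Why: Sterically controlled silylation of the primary hydroxyl followed by sulfonylation of the remaining secondary hydroxyl in the same flask; both are O–H substitutions, so C3 keeps its configuration.

Step 9
Reactants: 13 (3R)-1-[(tert-butyldiphenylsilyl)oxy]-5-[2-(pent-4-yn-1-yl)-1,3-dioxolan-2-yl]pentan-3-yl methanesulfonate
Product: 14 (3R)-1-[(tert-butyldiphenylsilyl)oxy]-6-oxoundec-10-yn-3-yl methanesulfonate
Conditions: TsOH·H2O (0.2 equiv), acetone/H2O (10:1), rt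
Reagents that add atoms: water, O
Why: Acid-catalysed ketal hydrolysis; with O3 sulfonylated and O1 silylated no hydroxyl can add to the liberated ketone, and the mesylate and the primary silyl ether tolerate the conditions.

Step 10
Reactants: 14 (3R)-1-[(tert-butyldiphenylsilyl)oxy]-6-oxoundec-10-yn-3-yl methanesulfonate
Product: 15 (3R,6RS)-1-[(tert-butyldiphenylsilyl)oxy]-6-hydroperoxy-6-methoxyundec-10-yn-3-yl methanesulfonate
Conditions: urea·H2O2 (5 equiv), Sc(OTf)3 (0.1 equiv), MeOH, 0 °C → rt
Reagents that add atoms: hydrogen peroxide (as its urea adduct), OO; methanol, CO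
Why: Acid-catalysed peroxyketalisation of a ketone with hydrogen peroxide in methanol gives the α-methoxy hydroperoxide; C6 forms as both epimers, which is harmless because it is equilibrated in step 14.

Step 11
Reactants: 15 (3R,6RS)-1-[(tert-butyldiphenylsilyl)oxy]-6-hydroperoxy-6-methoxyundec-10-yn-3-yl methanesulfonate
Product: 16 tert-butyl{2-[(3S,6RS)-6-methoxy-6-(pent-4-yn-1-yl)-1,2-dioxan-3-yl]ethoxy}diphenylsilane
Conditions: KOtBu (1.1 equiv), 18-crown-6 (1.1 equiv), THF (0.01 M), 0 °C
Reagents that add atoms: none
Why: Intramolecular alkylation of a hydroperoxy-ketal anion by a secondary methanesulfonate (6-exo-tet SN2), a known route to 3-alkoxy-1,2-dioxanes; backside attack inverts C3 from R to S. With no carbonyl at C1 or C6 neither E1cB elimination nor enolate cyclisation can compete.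

Step 12
Reactants: 16 tert-butyl{2-[(3S,6RS)-6-methoxy-6-(pent-4-yn-1-yl)-1,2-dioxan-3-yl]ethoxy}diphenylsilane
Product: 17 2-[(3S,6RS)-6-methoxy-6-(pent-4-yn-1-yl)-1,2-dioxan-3-yl]ethan-1-ol
Conditions: Bu4NF (1.5 equiv), AcOH (1.5 equiv), THF, 0 °C → rt
Reagents that add atoms: none
Why: Fluoride desilylation; dialkyl peroxides and peroxyketals are inert to buffered fluoride.

Step 13
Reactants: 17 2-[(3S,6RS)-6-methoxy-6-(pent-4-yn-1-yl)-1,2-dioxan-3-yl]ethan-1-ol
Product: 18 2-[(3S,6RS)-6-methoxy-6-(pent-4-yn-1-yl)-1,2-dioxan-3-yl]acetic acid
Conditions: TEMPO (0.2 equiv), PhI(OAc)2 (2.5 equiv), MeCN/H2O (1:1), rt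
Reagents that add atoms: water, O
Why: Oxoammonium-mediated oxidation of a primary alcohol through the aldehyde hydrate to the acid; the oxidant does not attack the O–O bond or the alkyne, and the weakly acidic medium keeps the transient β-peroxy aldehyde from eliminating. Any exchange of the C6 methoxy group for hydroxyl is reversed in step 14.

Step 14
Reactants: 18 2-[(3S,6RS)-6-methoxy-6-(pent-4-yn-1-yl)-1,2-dioxan-3-yl]acetic acid
Product: 19 methyl 2-[(3S,6R)-6-methoxy-6-(pent-4-yn-1-yl)-1,2-dioxan-3-yl]acetate
Conditions: HCl (0.05 M) in MeOH, 0 °C → rt
Reagents that add atoms: methanol, CO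
Why: Fischer esterification together with acid-catalysed ketal exchange through the C6 peroxycarbenium ion. Under thermodynamic control the methoxy group should take the axial (anomeric) position with the C3 and C6 carbon chains equatorial, which is the 6R epimer dictated by the fixed 3S centre.

Step 15
Reactants: 20 dec-9-en-1-ol
Product: 21 dec-9-enal
Conditions: TEMPO (0.1 equiv), PhI(OAc)2 (1.1 equiv), CH2Cl2, rt
Reagents that add atoms: none
Why: Oxoammonium-mediated oxidation of a primary alcohol stops at the aldehyde in the absence of water and leaves the terminal alkene alone.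

Step 16
Reactants: 21 dec-9-enal
Product: 22 (1E)-1-iodoundeca-1,10-diene
Conditions: CrCl2 (6 equiv), CHI3 (2 equiv), THF/1,4-dioxane (1:6), 0 °C → rt
Reagents that add atoms: iodoform, IC(I)I
Why: Takai olefination; the geminal dichromium species adds to the aldehyde and anti-elimination gives predominantly the E vinyl iodide.

Step 17
Reactants: 19 methyl 2-[(3S,6R)-6-methoxy-6-(pent-4-yn-1-yl)-1,2-dioxan-3-yl]acetate; 22 (1E)-1-iodoundeca-1,10-diene
Product: 23 methyl 2-[(3S,6R)-6-[(6E)-hexadeca-6,15-dien-4-yn-1-yl]-6-methoxy-1,2-dioxan-3-yl]acetate
Conditions: Pd(PPh3)4 (5 mol %), CuI (10 mol %), iPr2NH (3 equiv), THF, degassed, rt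
Reagents that add atoms: none
Why: Sonogashira coupling of a terminal alkyne with a vinyl iodide proceeds with retention of the E geometry. Palladium/copper couplings are known to tolerate 1,2-dioxanes at room temperature, and the weak amine base leaves the C2 protons and C3 alone.

## Compound list

1 | 3-[(tert-butyldimethylsilyl)oxy]pentanedioic anhydride (4-[(tert-butyldimethylsilyl)oxy]oxane-2,6-dione) | O=C1CC(O[Si](C)(C)C(C)(C)C)CC(=O)O1 | starting material
2 | (3R)-3-[(tert-butyldimethylsilyl)oxy]-5-methoxy-5-oxopentanoic acid | OC(=O)C[C@H](CC(=O)OC)O[Si](C)(C)C(C)(C)C | intermediate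
3 | hex-5-ynoic acid | C#CCCCC(=O)O | starting material
4 | 2,2-dimethyl-1,3-dioxane-4,6-dione (Meldrum's acid) | CC1(C)OC(=O)CC(=O)O1 | starting material
5 | 5-(1-hydroxyhex-5-yn-1-ylidene)-2,2-dimethyl-1,3-dioxane-4,6-dione | C#CCCCC(O)=C1C(=O)OC(C)(C)OC1=O | intermediate
6 | methyl 3-oxooct-7-ynoate | C#CCCCC(=O)CC(=O)OC | intermediate
7 | methyl 2-[2-(pent-4-yn-1-yl)-1,3-dioxolan-2-yl]acetate | C#CCCCC1(CC(=O)OC)OCCO1 | intermediate
8 | 2-[2-(pent-4-yn-1-yl)-1,3-dioxolan-2-yl]acetic acid | C#CCCCC1(CC(=O)O)OCCO1 | intermediate
9 | methyl (3R)-3-[(tert-butyldimethylsilyl)oxy]-5-[2-(pent-4-yn-1-yl)-1,3-dioxolan-2-yl]pentanoate | C#CCCCC1(OCCO1)CC[C@H](CC(=O)OC)O[Si](C)(C)C(C)(C)C | intermediate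
10 | methyl (3R)-3-hydroxy-5-[2-(pent-4-yn-1-yl)-1,3-dioxolan-2-yl]pentanoate | C#CCCCC1(OCCO1)CC[C@H](CC(=O)OC)O | intermediate
11 | (3R)-5-[2-(pent-4-yn-1-yl)-1,3-dioxolan-2-yl]pentane-1,3-diol | C#CCCCC1(OCCO1)CC[C@H](CCO)O | intermediate
12 | (3R)-1-[(tert-butyldiphenylsilyl)oxy]-5-[2-(pent-4-yn-1-yl)-1,3-dioxolan-2-yl]pentan-3-ol | C#CCCCC1(OCCO1)CC[C@H](CCO[Si](c1ccccc1)(c1ccccc1)C(C)(C)C)O | intermediate
13 | (3R)-1-[(tert-butyldiphenylsilyl)oxy]-5-[2-(pent-4-yn-1-yl)-1,3-dioxolan-2-yl]pentan-3-yl methanesulfonate | C#CCCCC1(OCCO1)CC[C@H](CCO[Si](c1ccccc1)(c1ccccc1)C(C)(C)C)OS(C)(=O)=O | intermediate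
14 | (3R)-1-[(tert-butyldiphenylsilyl)oxy]-6-oxoundec-10-yn-3-yl methanesulfonate | C#CCCCC(=O)CC[C@H](CCO[Si](c1ccccc1)(c1ccccc1)C(C)(C)C)OS(C)(=O)=O | intermediate
15 | (3R,6RS)-1-[(tert-butyldiphenylsilyl)oxy]-6-hydroperoxy-6-methoxyundec-10-yn-3-yl methanesulfonate | C#CCCCC(OC)(OO)CC[C@H](CCO[Si](c1ccccc1)(c1ccccc1)C(C)(C)C)OS(C)(=O)=O | intermediate
16 | tert-butyl{2-[(3S,6RS)-6-methoxy-6-(pent-4-yn-1-yl)-1,2-dioxan-3-yl]ethoxy}diphenylsilane | C#CCCCC1(OC)CC[C@@H](CCO[Si](c2ccccc2)(c2ccccc2)C(C)(C)C)OO1 | intermediate
17 | 2-[(3S,6RS)-6-methoxy-6-(pent-4-yn-1-yl)-1,2-dioxan-3-yl]ethan-1-ol | C#CCCCC1(OC)CC[C@@H](CCO)OO1 | intermediate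
18 | 2-[(3S,6RS)-6-methoxy-6-(pent-4-yn-1-yl)-1,2-dioxan-3-yl]acetic acid | C#CCCCC1(OC)CC[C@@H](CC(=O)O)OO1 | intermediate
19 | methyl 2-[(3S,6R)-6-methoxy-6-(pent-4-yn-1-yl)-1,2-dioxan-3-yl]acetate | C#CCCC[C@]1(OC)CC[C@@H](CC(=O)OC)OO1 | intermediate
20 | dec-9-en-1-ol | C=CCCCCCCCCO | starting material
21 | dec-9-enal | C=CCCCCCCCC=O | intermediate
22 | (1E)-1-iodoundeca-1,10-diene | C=CCCCCCCC/C=C/I | intermediate
23 | methyl 2-[(3S,6R)-6-[(6E)-hexadeca-6,15-dien-4-yn-1-yl]-6-methoxy-1,2-dioxan-3-yl]acetate | C=CCCCCCCC/C=C/C#CCCC[C@]1(OC)CC[C@@H](CC(=O)OC)OO1 | target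

## Step count and least certain steps

Total: 17 steps. Longest linear sequence: 14 steps (steps 2–14 and 17, from hex-5-ynoic acid 3).

**Step 5 (key step).** Four processes could lower the yield: statistical homo-coupling that consumes 8; 5-exo-dig cyclisation of the C5 radical onto the alkyne before it couples; further oxidation of the radicals to cations with capture by methanol; and loss of the dioxolane in the weakly acidic electrolyte followed by decarboxylation of the freed β-keto acid.

Fallback (from 2 and 6, back at 9): the same C4–C5 bond is made by enolate alkylation. Decarboxylative iodination of 2 (PhI(OAc)2, I2, visible light) would give methyl (3S)-3-[(tert-butyldimethylsilyl)oxy]-4-iodobutanoate F1. The potassium enolate of β-keto ester 6 (K2CO3, DMF) is alkylated with it at the carbon between the two carbonyl groups to give dimethyl (2RS,4R)-4-[(tert-butyldimethylsilyl)oxy]-2-(hex-5-ynoyl)hexanedioate F2. Krapcho demethoxycarbonylation (LiCl, wet DMSO, heat) leaves methyl (3R)-3-[(tert-butyldimethylsilyl)oxy]-6-oxoundec-10-ynoate F3, whose ketone is ketalised (1,2-bis(trimethylsilyloxy)ethane, TMSOTf, −78 °C) to 9.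

**Step 11.** Base-induced E2 elimination of the secondary mesylate toward C2 or C4 may compete with the 6-exo displacement, and the hydroperoxy-ketal anion may decompose before it closes.

Fallback (from 13, back at 16): O2–C3 is formed between two molecules and the ring is closed at C6 instead. Displacement of the mesylate of 13 by 2-methoxypropan-2-yl hydroperoxide with CsOH in DMF, a known hydroperoxide-anion equivalent for sulfonates, would give with inversion tert-butyl{[(3S)-3-[(2-methoxypropan-2-yl)peroxy]-5-[2-(pent-4-yn-1-yl)-1,3-dioxolan-2-yl]pentyl]oxy}diphenylsilane F4. In acidic methanol (TsOH) the peroxide protecting group is exchanged off and the freed C3 hydroperoxide closes onto C6 by transketalisation to 16, mainly as its thermodynamic C6 epimer.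

**Step 10.** Peroxyketalisation is an equilibrium and may stop short or drift to the geminal dihydroperoxide and the dimethyl ketal. Slow solvolysis of the mesylate with participation of the C6 oxygen is a second loss.

Fallback (from 14, back at 15): the hydroperoxy ketal is made by trapping a carbonyl oxide. Methylenation of 14 (Zn, CH2Br2, TiCl4) would give (3R)-1-[(tert-butyldiphenylsilyl)oxy]-6-methylideneundec-10-yn-3-yl methanesulfonate F5. Ozonolysis at −78 °C in CH2Cl2/MeOH, stopped at the first excess of ozone so that the alkyne is spared, cleaves the 1,1-disubstituted alkene to formaldehyde and the C6 carbonyl oxide, which methanol captures as 15 under neutral conditions.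

**Step 14.** Esterification may be too slow at an acid strength the peroxyketal tolerates, and stronger acid may open the ring or cleave the O–O bond before C6 has equilibrated.

Fallback (from 18, back at 19): the two tasks are separated. Trimethylsilyldiazomethane in toluene/methanol would esterify 18 without acid to methyl 2-[(3S,6RS)-6-methoxy-6-(pent-4-yn-1-yl)-1,2-dioxan-3-yl]acetate F6. C6 is then equilibrated on the ester with pyridinium p-toluenesulfonate in methanol to 19; any remaining 6S epimer is separated by chromatography and recycled.

**Step 16.** Incomplete E selectivity in the olefination would carry a Z iodide into the final coupling, where the isomers are hard to separate.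

Fallback (from 21, back at 22): the geometry is fixed by a syn addition instead of an olefination. Homologation of 21 with dimethyl (1-diazo-2-oxopropyl)phosphonate (K2CO3, MeOH) would give undec-10-en-1-yne F7. Hydrozirconation with one equivalent of Cp2Zr(H)Cl, which takes the terminal alkyne before the terminal alkene, and iodinolysis (I2) give 22 as the E isomer only.

## Further compounds

F1 | step 5 | methyl (3S)-3-[(tert-butyldimethylsilyl)oxy]-4-iodobutanoate | IC[C@H](CC(=O)OC)O[Si](C)(C)C(C)(C)C
F2 | step 5 | dimethyl (2RS,4R)-4-[(tert-butyldimethylsilyl)oxy]-2-(hex-5-ynoyl)hexanedioate | C#CCCCC(=O)C(C(=O)OC)C[C@H](CC(=O)OC)O[Si](C)(C)C(C)(C)C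
F3 | step 5 | methyl (3R)-3-[(tert-butyldimethylsilyl)oxy]-6-oxoundec-10-ynoate | C#CCCCC(=O)CC[C@H](CC(=O)OC)O[Si](C)(C)C(C)(C)C
F4 | step 11 | tert-butyl{[(3S)-3-[(2-methoxypropan-2-yl)peroxy]-5-[2-(pent-4-yn-1-yl)-1,3-dioxolan-2-yl]pentyl]oxy}diphenylsilane | C#CCCCC1(OCCO1)CC[C@@H](CCO[Si](c1ccccc1)(c1ccccc1)C(C)(C)C)OOC(C)(C)OC
F5 | step 10 | (3R)-1-[(tert-butyldiphenylsilyl)oxy]-6-methylideneundec-10-yn-3-yl methanesulfonate | C#CCCCC(=C)CC[C@H](CCO[Si](c1ccccc1)(c1ccccc1)C(C)(C)C)OS(C)(=O)=O
F6 | step 14 | methyl 2-[(3S,6RS)-6-methoxy-6-(pent-4-yn-1-yl)-1,2-dioxan-3-yl]acetate | C#CCCCC1(OC)CC[C@@H](CC(=O)OC)OO1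
F7 | step 16 | undec-10-en-1-yne | C=CCCCCCCCC#C
A1 | alternative 1 | 2-[(3S,6RS)-6-[(6E)-hexadeca-6,15-dien-4-yn-1-yl]-6-methoxy-1,2-dioxan-3-yl]acetic acid (C6 epimers) | C=CCCCCCCC/C=C/C#CCCCC1(OC)CC[C@@H](CC(=O)O)OO1
A2 | alternative 1 | (4R)-4-[(9E)-3,3-dimethoxynonadeca-9,18-dien-7-yn-1-yl]oxetan-2-one | C=CCCCCCCC/C=C/C#CCCCC(OC)(OC)CC[C@@H]1CC(=O)O1
A3 | alternative 2 | methyl (12E)-3,6-dioxodocosa-12,21-dien-10-ynoate | C=CCCCCCCC/C=C/C#CCCCC(=O)CCC(=O)CC(=O)OC
A4 | alternative 2 | (7E)-heptadeca-7,16-dien-5-ynal | C=CCCCCCCC/C=C/C#CCCCC=O
A5 | alternative 2 | methyl 5-chloro-3-oxopentanoate | COC(=O)CC(=O)CCCl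
A6 | alternative 2 | methyl 3-oxopent-4-enoate | C=CC(=O)CC(=O)OC
A7 | alternative 3 | methyl 2-[(3S,6R)-6-methoxy-6-{5-[tri(propan-2-yl)silyl]pent-4-yn-1-yl}-1,2-dioxan-3-yl]acetate | CC(C)[Si](C(C)C)(C(C)C)C#CCCC[C@]1(OC)CC[C@@H](CC(=O)OC)OO1
A8 | alternative 3 | (6-hydroperoxy-6-methoxydec-9-en-1-yn-1-yl)tri(propan-2-yl)silane | C=CCCC(OC)(OO)CCCC#C[Si](C(C)C)(C(C)C)C(C)C
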